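## Retrosynthetic overview

1. No ring is built. Ring A and ring B are two copies of the C2v-symmetric pyranone 1, each desymmetrised by lateral mono-chlorination (1 → 3), and the lateral stereocentres are then set by enantioconvergent nickel couplings of the racemic chloride.
2. Target 23 ⇐ 1,3-syn reduction (C7) of β-hydroxy ketone 21 ⇐ C7–C8 bond by nickel reductive acylation of ring-B chloride 9 with acid chloride 19 (sets C8). Locants are those of the nonene chain in the name of 23.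
3. Acid 18 ⇐ Evans syn aldol (C5, C6) on enal 13 ⇐ cross-metathesis of 11 with methacrolein ⇐ nickel vinylation of 3 (sets C2 next to ring A).
4. Chloride 9 ⇐ lateral chlorination of 7 ⇐ Felkin–Anh reduction of ketone 5 ⇐ nickel acylation of 3 with propanoyl chloride (sets both centres of the hydroxypentyl arm).
5. Order: the ring-A fragment (steps 6–10) and the ring-B fragment (steps 2–5) are made in parallel from 3 and joined in step 11.

Assumption: 1 is taken as a purchased heteroaromatic (it is also the one-pot product of 3-pentanone and propanoic acid in polyphosphoric acid); the sense of induction in the nickel vinylation is assigned by analogy with 1-arylethyl chlorides and would be checked on 11, with the antipodal ligand used if needed; in each nickel acylation, whichever Ph-BOX enantiomer gives the drawn ketone is meant, and the sense would be checked on 5.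

## Route

Step 1
Reactants: 1 2,6-diethyl-3,5-dimethyl-4H-pyran-4-one
Product: 3 2-(1-chloroethyl)-6-ethyl-3,5-dimethyl-4H-pyran-4-one (racemic), via lithium dienolate 2 (not isolated)
Conditions: LiN(SiMe3)2 (1.05 equiv), THF, −78 °C; then cannulated into C2Cl6 (1.3 equiv), THF, −78 °C
Reagents that add atoms: hexachloroethane, ClC(Cl)(Cl)C(Cl)(Cl)Cl
Why: Kinetic lateral (vinylogous) deprotonation of one ethyl group and electrophilic chlorination of the lithium dienolate replaces one of the four symmetry-related lateral hydrogens and so breaks the symmetry of 1; the new centre is left racemic on purpose because both enantiomers converge in steps 2 and 6.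

Step 2
Reactants: 3 2-(1-chloroethyl)-6-ethyl-3,5-dimethyl-4H-pyran-4-one (1.5 equiv); 4 propanoyl chloride
Product: 5 2-ethyl-3,5-dimethyl-6-[(2S)-3-oxopentan-2-yl]-4H-pyran-4-one
Conditions: NiCl2(dme) (10 mol %), Ph-BOX = 2,2'-(propane-2,2-diyl)bis(4-phenyl-4,5-dihydro-1,3-oxazole) (22 mol %, enantiomer chosen for the (S) centre of 5), Mn powder (3 equiv), 2,6-dimethylbenzoic acid (0.75 equiv), 3 Å molecular sieves, DMA/THF 3:7, 20 °C; quick filtration, used at once
Reagents that add atoms: none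
Why: Proposed new method: extension of the nickel-catalysed enantioconvergent reductive acyl cross-coupling of racemic 1-arylethyl chlorides with acid chlorides to a 1-(4-oxopyran-2-yl)ethyl chloride — chlorine abstraction gives a planar pyranone-stabilised lateral radical, the bis(oxazoline)-bound acylnickel species captures it, and reductive elimination from trivalent nickel sets the (S) centre under ligand control, while the base-free medium keeps the epimerisable α-pyranyl ketone intact.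

Step 3
Reactants: 5 2-ethyl-3,5-dimethyl-6-[(2S)-3-oxopentan-2-yl]-4H-pyran-4-one
Product: 6 2-ethyl-6-[(2R,3R)-3-hydroxypentan-2-yl]-3,5-dimethyl-4H-pyran-4-one
Conditions: LiBH(s-Bu)3 (1.2 equiv), THF, −78 °C; then H2O
Reagents that add atoms: none
Why: Felkin–Anh reduction in which the bulky hydride attacks anti to the perpendicular pyranyl group and past the small hydrogen gives the 2,3-anti alcohol (new carbinol R), and the fully substituted, electron-rich ring carbonyl is not reduced at −78 °C.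

Step 4
Reactants: 6 2-ethyl-6-[(2R,3R)-3-hydroxypentan-2-yl]-3,5-dimethyl-4H-pyran-4-one
Product: 7 2-ethyl-3,5-dimethyl-6-[(2R,3R)-3-(triethylsilyloxy)pentan-2-yl]-4H-pyran-4-one
Conditions: Et3SiCl, imidazole, DMF, 0 °C to rt
Reagents that add atoms: chlorotriethylsilane, CC[Si](Cl)(CC)CC
Why: Standard silylation with the chloride and imidazole protects the alcohol without the silyl triflate/amine combination that would activate the ring carbonyl and risk lateral enolisation.

Step 5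
Reactants: 7 2-ethyl-3,5-dimethyl-6-[(2R,3R)-3-(triethylsilyloxy)pentan-2-yl]-4H-pyran-4-one
Product: 9 2-(1-chloroethyl)-3,5-dimethyl-6-[(2R,3R)-3-(triethylsilyloxy)pentan-2-yl]-4H-pyran-4-one (both epimers at the chlorinated carbon), via lithium dienolate 8 (not isolated)
Conditions: LiN(SiMe3)2 (1.05 equiv), THF, −78 °C; then C2Cl6 (1.3 equiv), −78 °C
Reagents that add atoms: hexachloroethane, ClC(Cl)(Cl)C(Cl)(Cl)Cl
Why: Lateral lithiation takes the only remaining lateral CH2 (the methine of the silyloxy arm is hindered and its dienolate would suffer allylic 1,3-strain with the ring methyl), and enolate chlorination gives an epimer mixture that does not matter for the stereoconvergent coupling of step 11.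

Step 6
Reactants: 3 2-(1-chloroethyl)-6-ethyl-3,5-dimethyl-4H-pyran-4-one; 10 bromoethene (1.0 M in THF, 1.5 equiv)
Product: 11 2-[(2S)-but-3-en-2-yl]-6-ethyl-3,5-dimethyl-4H-pyran-4-one
Conditions: NiCl2(dme) (10 mol %), (3aR,3a'R,8aS,8a'S)-2,2'-(cyclopropane-1,1-diyl)bis(3a,8a-dihydro-8H-indeno[1,2-d]oxazole) (11 mol %), Mn powder (3 equiv), NaI (0.5 equiv), DMA, 0 °C
Reagents that add atoms: none
Why: Proposed new method: extension of the nickel-catalysed asymmetric reductive cross-coupling of vinyl bromides with racemic benzylic chlorides to the pyranyl chloride 3 and the parent bromoethene — the lateral radical from either enantiomer of 3 combines with the chiral alkenylnickel complex so that the ligand sets the (S) allylic centre, and the neutral conditions leave the new lateral, allylic C–H untouched.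

Step 7
Reactants: 11 2-[(2S)-but-3-en-2-yl]-6-ethyl-3,5-dimethyl-4H-pyran-4-one; 12 methacrolein (10 equiv)
Product: 13 (2E,4S)-4-(6-ethyl-3,5-dimethyl-4-oxo-4H-pyran-2-yl)-2-methylpent-2-enal
Conditions: second-generation Grubbs catalyst (5 mol %), 1,4-benzoquinone (10 mol %), CH2Cl2, 40 °C
Reagents that add atoms: none
Why: Olefin cross-metathesis of the monosubstituted alkene with excess methacrolein gives the thermodynamically favoured (E)-trisubstituted enal with loss of ethene, and benzoquinone suppresses ruthenium hydride migration of the double bond into conjugation with ring A, so the allylic centre is kept.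

Step 8
Reactants: 13 (2E,4S)-4-(6-ethyl-3,5-dimethyl-4-oxo-4H-pyran-2-yl)-2-methylpent-2-enal; 14 (4R)-4-benzyl-3-propanoyl-1,3-oxazolidin-2-one (1.3 equiv)
Product: 16 (4R)-4-benzyl-3-[(2R,3R,4E,6S)-6-(6-ethyl-3,5-dimethyl-4-oxo-4H-pyran-2-yl)-3-hydroxy-2,4-dimethylhept-4-enoyl]-1,3-oxazolidin-2-one, via boron enolate 15 (not isolated)
Conditions: Bu2BOTf (1.25 equiv), Et3N (1.5 equiv), CH2Cl2, 0 °C; then 13, −78 to 0 °C; then pH 7 buffer, MeOH, 30% H2O2, 0 °C
Reagents that add atoms: none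
Why: Evans syn aldol in which the (Z)-boron enolate reacts through a closed Zimmerman–Traxler chair on the face away from the benzyl group to give the (2R,3R) syn adduct regardless of the remote allylic centre, the imide being in excess over Bu2BOTf so that no free boron triflate remains to activate the pyranone.

Step 9
Reactants: 16 (4R)-4-benzyl-3-[(2R,3R,4E,6S)-6-(6-ethyl-3,5-dimethyl-4-oxo-4H-pyran-2-yl)-3-hydroxy-2,4-dimethylhept-4-enoyl]-1,3-oxazolidin-2-one
Product: 17 (4R)-4-benzyl-3-[(2R,3R,4E,6S)-6-(6-ethyl-3,5-dimethyl-4-oxo-4H-pyran-2-yl)-2,4-dimethyl-3-(triethylsilyloxy)hept-4-enoyl]-1,3-oxazolidin-2-one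
Conditions: Et3SiCl, imidazole, DMAP (cat.), DMF, rt
Reagents that add atoms: chlorotriethylsilane, CC[Si](Cl)(CC)CC
Why: Silylation of the secondary alcohol blocks retro-aldol cleavage and self-acylation in the next two steps, again without a silyl triflate.

Step 10
Reactants: 17 (4R)-4-benzyl-3-[(2R,3R,4E,6S)-6-(6-ethyl-3,5-dimethyl-4-oxo-4H-pyran-2-yl)-2,4-dimethyl-3-(triethylsilyloxy)hept-4-enoyl]-1,3-oxazolidin-2-one
Product: 18 (2R,3R,4E,6S)-6-(6-ethyl-3,5-dimethyl-4-oxo-4H-pyran-2-yl)-2,4-dimethyl-3-(triethylsilyloxy)hept-4-enoic acid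
Conditions: LiOH, 30% H2O2, THF/H2O 3:1, 0 °C; then Na2SO3; 1 M HCl to pH 4
Reagents that add atoms: hydrogen peroxide (as LiOOH), OO
Why: Hydroperoxide attacks the exocyclic imide carbonyl selectively (LiOOH auxiliary cleavage), releasing the acid without epimerising the α-centre and returning the auxiliary.

Step 11
Reactants: 18 (2R,3R,4E,6S)-6-(6-ethyl-3,5-dimethyl-4-oxo-4H-pyran-2-yl)-2,4-dimethyl-3-(triethylsilyloxy)hept-4-enoic acid; 9 2-(1-chloroethyl)-3,5-dimethyl-6-[(2R,3R)-3-(triethylsilyloxy)pentan-2-yl]-4H-pyran-4-one (1.2 equiv)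
Product: 20 2-ethyl-3,5-dimethyl-6-[(2S,3E,5R,6R,8R)-4,6-dimethyl-7-oxo-8-{3,5-dimethyl-4-oxo-6-[(2R,3R)-3-(triethylsilyloxy)pentan-2-yl]-4H-pyran-2-yl}-5-(triethylsilyloxy)non-3-en-2-yl]-4H-pyran-4-one, via acid chloride 19 (not isolated)
Conditions: 1-chloro-N,N,2-trimethylprop-1-en-1-amine (1.2 equiv), CH2Cl2, 0 °C to rt, evaporate; then 9, NiCl2(dme) (15 mol %), Ph-BOX = 2,2'-(propane-2,2-diyl)bis(4-phenyl-4,5-dihydro-1,3-oxazole) (33 mol %, enantiomer chosen for the C8 configuration of 20), Mn powder (3 equiv), 2,6-dimethylbenzoic acid (0.75 equiv), 3 Å molecular sieves, DMA/THF 3:7, 20 °C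
Reagents that add atoms: none
Why: Proposed new method: the enantioconvergent nickel-catalysed reductive acylation of step 2 used as the fragment union with an α-branched β-silyloxy acid chloride and the antipode of that step's ligand, because the new centre (C8, R in the ketone) is the local mirror image of the one made in step 2 — both epimers of 9 converge through the lateral radical, ligand control is expected to override the α-centre of the acyl partner, and the base-free reductive medium preserves the epimerisable centre between the ketone and ring B.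

Step 12
Reactants: 20 2-ethyl-3,5-dimethyl-6-[(2S,3E,5R,6R,8R)-4,6-dimethyl-7-oxo-8-{3,5-dimethyl-4-oxo-6-[(2R,3R)-3-(triethylsilyloxy)pentan-2-yl]-4H-pyran-2-yl}-5-(triethylsilyloxy)non-3-en-2-yl]-4H-pyran-4-one
Product: 21 2-ethyl-6-[(2S,3E,5R,6R,8R)-5-hydroxy-8-{6-[(2R,3R)-3-hydroxypentan-2-yl]-3,5-dimethyl-4-oxo-4H-pyran-2-yl}-4,6-dimethyl-7-oxonon-3-en-2-yl]-3,5-dimethyl-4H-pyran-4-one
Conditions: HF·pyridine, pyridine, THF, 0 °C
Reagents that add atoms: none
Why: Buffered fluoride removes both triethylsilyl ethers under mildly acidic conditions that avoid retro-aldol cleavage and enolisation of the β-hydroxy ketone.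

Step 13
Reactants: 21 2-ethyl-6-[(2S,3E,5R,6R,8R)-5-hydroxy-8-{6-[(2R,3R)-3-hydroxypentan-2-yl]-3,5-dimethyl-4-oxo-4H-pyran-2-yl}-4,6-dimethyl-7-oxonon-3-en-2-yl]-3,5-dimethyl-4H-pyran-4-one
Product: 23 2-ethyl-6-[(2S,3E,5R,6S,7S,8S)-5,7-dihydroxy-8-{6-[(2R,3R)-3-hydroxypentan-2-yl]-3,5-dimethyl-4-oxo-4H-pyran-2-yl}-4,6-dimethylnon-3-en-2-yl]-3,5-dimethyl-4H-pyran-4-one (target), via boron chelate 22 (not isolated)
Conditions: Et2BOMe (2.5 equiv), THF/MeOH 4:1, −78 °C; NaBH4 (2 equiv), −78 °C; then MeOH, evaporation (three times)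
Reagents that add atoms: none
Why: Narasaka–Prasad reduction in which the diethylboron chelate of the β-hydroxy ketone adopts a half-chair and external hydride adds axially gives the 1,3-syn diol, so the C7 carbinol (S) is syn to the C5 hydroxyl and C6 methyl and anti to the C8 methyl.

## Compound list

1 | 2,6-diethyl-3,5-dimethyl-4H-pyran-4-one | CCc1oc(CC)c(C)c(=O)c1C | starting material
2 | lithium 2-ethyl-6-ethylidene-3,5-dimethyl-6H-pyran-4-olate (formed in the flask) | CC=C1OC(CC)=C(C)C([O-])=C1C.[Li+] | intermediate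
3 | 2-(1-chloroethyl)-6-ethyl-3,5-dimethyl-4H-pyran-4-one (racemic) | CCc1oc(C(C)Cl)c(C)c(=O)c1C | intermediate
4 | propanoyl chloride | CCC(Cl)=O | starting material
5 | 2-ethyl-3,5-dimethyl-6-[(2S)-3-oxopentan-2-yl]-4H-pyran-4-one | CCC(=O)[C@@H](C)c1oc(CC)c(C)c(=O)c1C | intermediate
6 | 2-ethyl-6-[(2R,3R)-3-hydroxypentan-2-yl]-3,5-dimethyl-4H-pyran-4-one | CCc1oc([C@H](C)[C@H](O)CC)c(C)c(=O)c1C | intermediate
7 | 2-ethyl-3,5-dimethyl-6-[(2R,3R)-3-(triethylsilyloxy)pentan-2-yl]-4H-pyran-4-one | CCc1oc([C@H](C)[C@H](O[Si](CC)(CC)CC)CC)c(C)c(=O)c1C | intermediate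
8 | lithium 2-ethylidene-3,5-dimethyl-6-[(2R,3R)-3-(triethylsilyloxy)pentan-2-yl]-2H-pyran-4-olate (formed in the flask) | CC=C1OC([C@H](C)[C@H](O[Si](CC)(CC)CC)CC)=C(C)C([O-])=C1C.[Li+] | intermediate
9 | 2-(1-chloroethyl)-3,5-dimethyl-6-[(2R,3R)-3-(triethylsilyloxy)pentan-2-yl]-4H-pyran-4-one (both epimers at the chlorinated carbon) | CC(Cl)c1oc([C@H](C)[C@H](O[Si](CC)(CC)CC)CC)c(C)c(=O)c1C | intermediate
10 | bromoethene | BrC=C | starting material
11 | 2-[(2S)-but-3-en-2-yl]-6-ethyl-3,5-dimethyl-4H-pyran-4-one | CCc1oc([C@@H](C)C=C)c(C)c(=O)c1C | intermediate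
12 | methacrolein (2-methylprop-2-enal) | CC(=C)C=O | starting material
13 | (2E,4S)-4-(6-ethyl-3,5-dimethyl-4-oxo-4H-pyran-2-yl)-2-methylpent-2-enal | CCc1oc([C@@H](C)/C=C(\C)C=O)c(C)c(=O)c1C | intermediate
14 | (4R)-4-benzyl-3-propanoyl-1,3-oxazolidin-2-one | CCC(=O)N1[C@H](Cc2ccccc2)COC1=O | starting material
15 | (4R)-4-benzyl-3-[(1Z)-1-(dibutylboranyloxy)prop-1-en-1-yl]-1,3-oxazolidin-2-one (formed in the flask) | C/C=C(\OB(CCCC)CCCC)N1[C@H](Cc2ccccc2)COC1=O | intermediate
16 | (4R)-4-benzyl-3-[(2R,3R,4E,6S)-6-(6-ethyl-3,5-dimethyl-4-oxo-4H-pyran-2-yl)-3-hydroxy-2,4-dimethylhept-4-enoyl]-1,3-oxazolidin-2-one | CCc1oc([C@@H](C)/C=C(\C)[C@H](O)[C@@H](C)C(=O)N2[C@H](Cc3ccccc3)COC2=O)c(C)c(=O)c1C | intermediate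
17 | (4R)-4-benzyl-3-[(2R,3R,4E,6S)-6-(6-ethyl-3,5-dimethyl-4-oxo-4H-pyran-2-yl)-2,4-dimethyl-3-(triethylsilyloxy)hept-4-enoyl]-1,3-oxazolidin-2-one | CCc1oc([C@@H](C)/C=C(\C)[C@H](O[Si](CC)(CC)CC)[C@@H](C)C(=O)N2[C@H](Cc3ccccc3)COC2=O)c(C)c(=O)c1C | intermediate
18 | (2R,3R,4E,6S)-6-(6-ethyl-3,5-dimethyl-4-oxo-4H-pyran-2-yl)-2,4-dimethyl-3-(triethylsilyloxy)hept-4-enoic acid | CCc1oc([C@@H](C)/C=C(\C)[C@H](O[Si](CC)(CC)CC)[C@@H](C)C(O)=O)c(C)c(=O)c1C | intermediate
19 | (2R,3R,4E,6S)-6-(6-ethyl-3,5-dimethyl-4-oxo-4H-pyran-2-yl)-2,4-dimethyl-3-(triethylsilyloxy)hept-4-enoyl chloride (formed in the flask) | CCc1oc([C@@H](C)/C=C(\C)[C@H](O[Si](CC)(CC)CC)[C@@H](C)C(Cl)=O)c(C)c(=O)c1C | intermediate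
20 | 2-ethyl-3,5-dimethyl-6-[(2S,3E,5R,6R,8R)-4,6-dimethyl-7-oxo-8-{3,5-dimethyl-4-oxo-6-[(2R,3R)-3-(triethylsilyloxy)pentan-2-yl]-4H-pyran-2-yl}-5-(triethylsilyloxy)non-3-en-2-yl]-4H-pyran-4-one | CCc1oc([C@@H](C)/C=C(\C)[C@H](O[Si](CC)(CC)CC)[C@@H](C)C(=O)[C@H](C)c2oc([C@H](C)[C@H](O[Si](CC)(CC)CC)CC)c(C)c(=O)c2C)c(C)c(=O)c1C | intermediate
21 | 2-ethyl-6-[(2S,3E,5R,6R,8R)-5-hydroxy-8-{6-[(2R,3R)-3-hydroxypentan-2-yl]-3,5-dimethyl-4-oxo-4H-pyran-2-yl}-4,6-dimethyl-7-oxonon-3-en-2-yl]-3,5-dimethyl-4H-pyran-4-one | CCc1oc([C@@H](C)/C=C(\C)[C@H](O)[C@@H](C)C(=O)[C@H](C)c2oc([C@H](C)[C@H](O)CC)c(C)c(=O)c2C)c(C)c(=O)c1C | intermediate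
22 | O-diethylboryl chelate of 21 (boron on the 5-oxygen and coordinated to the 7-ketone; formed in the flask) | CCc1oc([C@@H](C)/C=C(\C)[C@H](OB(CC)CC)[C@@H](C)C(=O)[C@H](C)c2oc([C@H](C)[C@H](O)CC)c(C)c(=O)c2C)c(C)c(=O)c1C | intermediate
23 | 2-ethyl-6-[(2S,3E,5R,6S,7S,8S)-5,7-dihydroxy-8-{6-[(2R,3R)-3-hydroxypentan-2-yl]-3,5-dimethyl-4-oxo-4H-pyran-2-yl}-4,6-dimethylnon-3-en-2-yl]-3,5-dimethyl-4H-pyran-4-one | CCc1oc([C@@H](C)/C=C(\C)[C@H](O)[C@@H](C)[C@H](O)[C@H](C)c2oc([C@H](C)[C@H](O)CC)c(C)c(=O)c2C)c(C)c(=O)c1C | target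

## Step count and risks

Total steps: 13. Longest linear sequence: 9 (steps 1, 6, 7, 8, 9, 10, 11, 12, 13); the ring-B branch is 8 steps (1, 2, 3, 4, 5, 11, 12, 13).

Most likely to fail:

**Step 11 (late nickel acylation).** The acid chloride is α-branched and chiral, so yield may drop (decarbonylation, slow radical capture) and the ligand may meet a mismatched substrate. The product also carries an epimerisable centre between the ketone and ring B. The fallback makes the C7–C8 bond by lateral aldol chemistry and sets out from 17 and 7. LiBH4 (THF, 1 equiv H2O, 0 °C) removes the auxiliary reductively to give (2S,3R,4E,6S)-6-(6-ethyl-3,5-dimethyl-4-oxo-4H-pyran-2-yl)-2,4-dimethyl-3-(triethylsilyloxy)hept-4-en-1-ol F1. Dess–Martin periodinane (NaHCO3, CH2Cl2) gives (2R,3R,4E,6S)-6-(6-ethyl-3,5-dimethyl-4-oxo-4H-pyran-2-yl)-2,4-dimethyl-3-(triethylsilyloxy)hept-4-enal F2. F2 is added at −78 °C to lithium dienolate 8 (from 7 and LiN(SiMe3)2) to give the 7-hydroxy bis(silyl ether) F3; Felkin–Anh addition places the 7-hydroxyl syn to the 6-methyl, and the 7,8-anti isomer is separated from its 8-epimer by chromatography. HF·pyridine then gives the target, so this path comes back to the route at 23.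

**Step 6 (nickel vinylation with bromoethene).** The unsubstituted vinyl partner and the pyranyl chloride are both outside the tested range, so the enantiomeric excess at C2 is uncertain. The fallback sets out from 3. DBU (CH2Cl2, rt) eliminates HCl to give 2-ethenyl-6-ethyl-3,5-dimethyl-4H-pyran-4-one F4. Nickel-catalysed asymmetric hydrovinylation ([Ni(C3H5)Br]2, a binaphthol-derived phosphoramidite, Na[B(C6H3(CF3)2)4], ethene 1 atm, CH2Cl2, −78 °C) then adds hydrogen and vinyl across the vinyl group in the Markovnikov sense and comes back to the route at 11.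

**Step 2 (first nickel acylation).** The pyranyl chloride may couple with low enantiomeric excess, and ketone 5 may racemise before reduction. The fallback sets out from 1 and replaces catalysis by resolution. Lithium dienolate 2 is acylated with N-methoxy-N-methylpropanamide (THF, −78 °C) to racemic 2-ethyl-3,5-dimethyl-6-(3-oxopentan-2-yl)-4H-pyran-4-one F5. LiBH(s-Bu)3 gives the racemic anti alcohol F6. Burkholderia cepacia lipase with vinyl acetate in tert-butyl methyl ether acylates the (3R) enantiomer (ethyl as the medium group, the branched pyranylethyl as the large group) to 2-ethyl-6-[(2R,3R)-3-acetoxypentan-2-yl]-3,5-dimethyl-4H-pyran-4-one F7 and leaves 2-ethyl-6-[(2S,3S)-3-hydroxypentan-2-yl]-3,5-dimethyl-4H-pyran-4-one F8, which can be recycled by oxidation back to F5. K2CO3 in MeOH cleaves F7 and comes back to the route at 6.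

## Further compounds

F1 | step 11 | (2S,3R,4E,6S)-6-(6-ethyl-3,5-dimethyl-4-oxo-4H-pyran-2-yl)-2,4-dimethyl-3-(triethylsilyloxy)hept-4-en-1-ol | CCc1oc([C@@H](C)/C=C(\C)[C@H](O[Si](CC)(CC)CC)[C@@H](C)CO)c(C)c(=O)c1C
F2 | step 11 | (2R,3R,4E,6S)-6-(6-ethyl-3,5-dimethyl-4-oxo-4H-pyran-2-yl)-2,4-dimethyl-3-(triethylsilyloxy)hept-4-enal | CCc1oc([C@@H](C)/C=C(\C)[C@H](O[Si](CC)(CC)CC)[C@@H](C)C=O)c(C)c(=O)c1C
F3 | step 11 | 2-ethyl-6-[(2S,3E,5R,6S,7S,8S)-7-hydroxy-8-{3,5-dimethyl-4-oxo-6-[(2R,3R)-3-(triethylsilyloxy)pentan-2-yl]-4H-pyran-2-yl}-4,6-dimethyl-5-(triethylsilyloxy)non-3-en-2-yl]-3,5-dimethyl-4H-pyran-4-one | CCc1oc([C@@H](C)/C=C(\C)[C@H](O[Si](CC)(CC)CC)[C@@H](C)[C@H](O)[C@H](C)c2oc([C@H](C)[C@H](O[Si](CC)(CC)CC)CC)c(C)c(=O)c2C)c(C)c(=O)c1C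
F4 | step 6 | 2-ethenyl-6-ethyl-3,5-dimethyl-4H-pyran-4-one | C=Cc1oc(CC)c(C)c(=O)c1C
F5 | step 2 | 2-ethyl-3,5-dimethyl-6-(3-oxopentan-2-yl)-4H-pyran-4-one (racemic) | CCC(=O)C(C)c1oc(CC)c(C)c(=O)c1C
F6 | step 2 | 2-ethyl-6-[(2R*,3R*)-3-hydroxypentan-2-yl]-3,5-dimethyl-4H-pyran-4-one (racemic anti alcohol, both enantiomers written) | CCc1oc([C@H](C)[C@H](O)CC)c(C)c(=O)c1C.CCc1oc([C@@H](C)[C@@H](O)CC)c(C)c(=O)c1C
F7 | step 2 | 2-ethyl-6-[(2R,3R)-3-acetoxypentan-2-yl]-3,5-dimethyl-4H-pyran-4-one | CCc1oc([C@H](C)[C@H](OC(C)=O)CC)c(C)c(=O)c1C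
F8 | step 2 | 2-ethyl-6-[(2S,3S)-3-hydroxypentan-2-yl]-3,5-dimethyl-4H-pyran-4-one | CCc1oc([C@@H](C)[C@@H](O)CC)c(C)c(=O)c1C
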